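Retrosynthesis cuts, in this order: the three O-benzyl bonds; the C2–aryl bond of the flavanone (ring B onto a chromone); ring C back to an acetyl group beside a masked phenol, with C2 from a one-carbon reagent; the acetyl–ring A bond; N–CH3 (from a carbamate); piperidine C4–C5; then N1–allyl and piperidine C2–C3 (allylation of a sulfinimine of protected phloroglucinaldehyde).
Forward order: ring A is bought; the piperidine is assembled on it and closed last at C4–C5 by ring-closing metathesis of an N-allyl/C-allyl 1,7-diene, saturated in the same pot; ring C (chromone) follows; ring B is added last.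
Enabling features: piperidine C3–C6 are unsubstituted CH2 groups and C4 and C5 each sit one CH2 away from the N1–C2 unit, so both halves of the ring are allyl groups on N1 and C2. In ring A the piperidine-bearing carbon lies para to the one differentiated oxygen, so making that oxygen O1 gives the 6-isomer whichever ortho carbon is acylated.
Stereochemistry: piperidine C2 (S) comes from (R)-tert-butanesulfinamide-controlled allylation of the aldimine; flavanone C2 (S) comes from ligand-controlled palladium-catalysed 1,4-arylation; the two centres are remote and set independently.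

Key step: step 6

Assumption: the target is made as the free base; in step 10 the sense of induction of the pyridine–oxazoline ligand is assigned by analogy with cyclic enones, and the other ligand antipode is used should the opposite sense be found.

Step 1
Reactants: 1 2,4,6-trihydroxybenzaldehyde; 2 chloromethyl methyl ether
Product: 3 2,6-dihydroxy-4-(methoxymethoxy)benzaldehyde
Conditions: MOMCl (1.0 equiv), K2CO3, acetone, 0 °C to rt
Reagents that add atoms: chloromethyl methyl ether (COCCl)
Why: Williamson-type O-alkylation in which the para-hydroxyl, the most acidic one and the only one not held in a hydrogen bond to the formyl oxygen, should react first with one equivalent of the chloride.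

Step 2
Reactants: 3 2,6-dihydroxy-4-(methoxymethoxy)benzaldehyde; 4 benzyl bromide
Product: 5 2,6-bis(benzyloxy)-4-(methoxymethoxy)benzaldehyde
Conditions: BnBr (2.5 equiv), K2CO3, DMF, 60 °C
Reagents that add atoms: benzyl bromide (BrCc1ccccc1)
Why: Williamson ether synthesis in which excess benzyl bromide in warm DMF should alkylate both hydrogen-bonded ortho-hydroxyls, leaving the para oxygen as the only differentiated one.

Step 3
Reactants: 5 2,6-bis(benzyloxy)-4-(methoxymethoxy)benzaldehyde; 6 (R)-2-methylpropane-2-sulfinamide; 7 allyl bromide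
Product: 9 (R)-N-[(1S)-1-[2,6-bis(benzyloxy)-4-(methoxymethoxy)phenyl]but-3-en-1-yl]-2-methylpropane-2-sulfinamide, via sulfinimine 8 (not isolated)
Conditions: Ti(OEt)4, THF, 60 °C; then indium powder, allyl bromide, 60 °C
Reagents that add atoms: (R)-2-methylpropane-2-sulfinamide (CC(C)(C)[S@@](=O)N); allyl bromide (C=CCBr)
Why: Ti(OEt)4-mediated condensation should give the (E)-N-sulfinyl aldimine, and indium-mediated Barbier-type allylation through a six-membered chair transition state with indium bound to the sulfinylimine unit should deliver the allyl group to the Si face of the (R)-sulfinimine, which sets the future piperidine C2 as S.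

Step 4
Reactants: 9 (R)-N-[(1S)-1-[2,6-bis(benzyloxy)-4-(methoxymethoxy)phenyl]but-3-en-1-yl]-2-methylpropane-2-sulfinamide; 10 methyl chloroformate
Product: 12 methyl N-[(1S)-1-[2,6-bis(benzyloxy)-4-(methoxymethoxy)phenyl]but-3-en-1-yl]carbamate, via primary amine 11 (not isolated)
Conditions: HCl (4 M in dioxane, 2 equiv), MeOH, 0 °C, 20 min; evaporate; then ClCO2Me, NaHCO3, CH2Cl2/H2O, 0 °C to rt
Reagents that add atoms: methyl chloroformate (COC(Cl)=O)
Why: Acidolysis of the N–S bond is fast at 0 °C, so the aryl MOM ether and the benzylic C–N bond should survive the brief exposure, and the freed amine is acylated under Schotten–Baumann conditions without touching the stereocenter.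

Step 5
Reactants: 12 methyl N-[(1S)-1-[2,6-bis(benzyloxy)-4-(methoxymethoxy)phenyl]but-3-en-1-yl]carbamate; 7 allyl bromide
Product: 13 methyl N-allyl-N-[(1S)-1-[2,6-bis(benzyloxy)-4-(methoxymethoxy)phenyl]but-3-en-1-yl]carbamate
Conditions: NaH, DMF, 0 °C; then allyl bromide, rt
Reagents that add atoms: allyl bromide (C=CCBr)
Why: N-Alkylation of the carbamate anion by SN2 displacement on allyl bromide is standard for NH-carbamates and completes the 1,7-diene without affecting C2.

Step 6
Reactants: 13 methyl N-allyl-N-[(1S)-1-[2,6-bis(benzyloxy)-4-(methoxymethoxy)phenyl]but-3-en-1-yl]carbamate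
Product: 15 methyl (2S)-2-[2,6-bis(benzyloxy)-4-(methoxymethoxy)phenyl]piperidine-1-carboxylate, via tetrahydropyridine carbamate 14 (not isolated)
Conditions: second-generation Grubbs catalyst RuCl2(=CHPh)(H2IMes)(PCy3) (5 mol %), CH2Cl2 (0.02 M), 40 °C; then H2 (7 atm), MeOH, NEt3 (cat.), 60 °C, same vessel
Reagents that add atoms: none
Why: The ruthenium benzylidene is exchanged for an alkylidene on one terminal vinyl group, [2+2] cycloaddition with the second vinyl group gives a ruthenacyclobutane, and its cycloreversion forms the C4=C5 bond and releases ethylene, whose loss makes the closure irreversible. The closest known reaction type is ring-closing metathesis of N-acyl N-allyl homoallylamines to 1,2,3,6-tetrahydropyridines, run in tandem with hydrogenation by the ruthenium hydride that the spent alkylidene forms under H2. The six-membered ring is closed between the two internal alkene carbons of a 1,7-diene (C4 from the allyl group on C2, C5 from the allyl group on N1), the two terminal CH2 groups leaving together. No stereocenter is formed: C2 should keep the S configuration set in step 3 because its C–H bond lies two atoms from the new alkene and the conditions are neutral, so the electron-rich benzylic C2–N1 bond cannot ionise. The step needs ring closure to beat oligomerisation and needs the alkene to be saturated without loss of the benzyl ethers; the first is secured by high dilution and by the carbamate, which removes the basic lone pair that would bind ruthenium and, through allylic strain against the 2,6-disubstituted aryl group, turns the two allyl arms toward each other, and the second by the ruthenium hydride, which does not hydrogenolyse benzyl or MOM ethers. The carbamate is not removed afterwards but reduced to the N-methyl group in step 7.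

Step 7
Reactants: 15 methyl (2S)-2-[2,6-bis(benzyloxy)-4-(methoxymethoxy)phenyl]piperidine-1-carboxylate
Product: 16 (2S)-2-[2,6-bis(benzyloxy)-4-(methoxymethoxy)phenyl]-1-methylpiperidine
Conditions: LiAlH4, THF, reflux; H2O/aq. NaOH work-up
Reagents that add atoms: none
Why: LiAlH4 reduction of a carbamate to the N-methyl amine is a standard transformation, so the nitrogen protecting group becomes the N-methyl group of the target while the ethers and C2 stay untouched.

Step 8
Reactants: 16 (2S)-2-[2,6-bis(benzyloxy)-4-(methoxymethoxy)phenyl]-1-methylpiperidine; 17 N-methoxy-N-methylacetamide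
Product: 18 1-[2,4-bis(benzyloxy)-6-(methoxymethoxy)-3-[(2S)-1-methylpiperidin-2-yl]phenyl]ethan-1-one
Conditions: n-BuLi, THF, 0 °C; then MeC(O)N(OMe)Me, −78 °C to rt; aq. NH4Cl
Reagents that add atoms: N-methoxy-N-methylacetamide (CC(=O)N(C)OC)
Why: Directed ortho-metalation should occur at the ring C–H flanked by the MOM ether and a benzyl ether (the two free ring positions are equivalent), and the N-methoxy-N-methylamide stops at the ketone through its stable chelated tetrahedral adduct.

Step 9
Reactants: 18 1-[2,4-bis(benzyloxy)-6-(methoxymethoxy)-3-[(2S)-1-methylpiperidin-2-yl]phenyl]ethan-1-one; 19 N,N-dimethylformamide dimethyl acetal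
Product: 21 5,7-bis(benzyloxy)-6-[(2S)-1-methylpiperidin-2-yl]-4H-chromen-4-one, via enaminone 20 (not isolated)
Conditions: Me2NCH(OMe)2, toluene, 105 °C; evaporate; then conc. HCl, MeOH, 40 °C; aq. NaHCO3
Reagents that add atoms: N,N-dimethylformamide dimethyl acetal (COC(OC)N(C)C)
Why: Condensation of the methyl ketone with the amide acetal gives an enaminone, and acid then removes the MOM ether so that the freed phenol adds to the β-carbon with loss of dimethylamine (enaminone route to chromones), which fixes the oxygen para to the piperidine-bearing carbon as O1 and hence the piperidine at C6.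

Step 10
Reactants: 21 5,7-bis(benzyloxy)-6-[(2S)-1-methylpiperidin-2-yl]-4H-chromen-4-one; 22 4-(benzyloxy)phenylboronic acid
Product: 23 (2S)-5,7-bis(benzyloxy)-2-[4-(benzyloxy)phenyl]-6-[(2S)-1-methylpiperidin-2-yl]-2,3-dihydro-4H-chromen-4-one
Conditions: Pd(OCOCF3)2 (10 mol %), (R)-t-BuPyOx (12 mol %), NH4PF6, H2O, ClCH2CH2Cl, 60 °C; 21 charged as its trifluoroacetate salt
Reagents that add atoms: 4-(benzyloxy)phenylboronic acid (OB(O)c1ccc(OCc2ccccc2)cc1)
Why: In this palladium-catalysed asymmetric conjugate addition of an arylboronic acid to a chromone, transmetalation gives a cationic aryl complex of divalent palladium held by the pyridine–oxazoline ligand, insertion of C2=C3 should place the aryl group on C2 from the face left open by the tert-butyl group (2S expected with the (R)-ligand), and protonation of the palladium enolate releases the flavanone under base-free conditions that should not open ring C.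

Step 11
Reactants: 23 (2S)-5,7-bis(benzyloxy)-2-[4-(benzyloxy)phenyl]-6-[(2S)-1-methylpiperidin-2-yl]-2,3-dihydro-4H-chromen-4-one
Product: 24 (2S)-5,7-dihydroxy-2-(4-hydroxyphenyl)-6-[(2S)-1-methylpiperidin-2-yl]-2,3-dihydro-4H-chromen-4-one
Conditions: H2 (1 atm), Pd/C (10% palladium on carbon), EtOAc/MeOH, rt
Reagents that add atoms: none
Why: Hydrogenolysis of the three aryl benzyl ethers under neutral conditions at room temperature should be much faster than cleavage of the benzylic C2–O1 or C–N bonds and should leave both stereocenters untouched.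

Compound list
1 | 2,4,6-trihydroxybenzaldehyde | O=Cc1c(O)cc(O)cc1O | starting material
2 | chloromethyl methyl ether | COCCl | starting material
3 | 2,6-dihydroxy-4-(methoxymethoxy)benzaldehyde | O=Cc1c(O)cc(OCOC)cc1O | intermediate
4 | benzyl bromide | BrCc1ccccc1 | starting material
5 | 2,6-bis(benzyloxy)-4-(methoxymethoxy)benzaldehyde | O=Cc1c(OCc2ccccc2)cc(OCOC)cc1OCc1ccccc1 | intermediate
6 | (R)-2-methylpropane-2-sulfinamide | CC(C)(C)[S@@](=O)N | starting material
7 | allyl bromide | C=CCBr | starting material
8 | (R,E)-N-[2,6-bis(benzyloxy)-4-(methoxymethoxy)benzylidene]-2-methylpropane-2-sulfinamide | CC(C)(C)[S@@](=O)/N=C/c1c(OCc2ccccc2)cc(OCOC)cc1OCc1ccccc1 | intermediate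
9 | (R)-N-[(1S)-1-[2,6-bis(benzyloxy)-4-(methoxymethoxy)phenyl]but-3-en-1-yl]-2-methylpropane-2-sulfinamide | CC(C)(C)[S@@](=O)N[C@@H](CC=C)c1c(OCc2ccccc2)cc(OCOC)cc1OCc1ccccc1 | intermediate
10 | methyl chloroformate | COC(Cl)=O | starting material
11 | (1S)-1-[2,6-bis(benzyloxy)-4-(methoxymethoxy)phenyl]but-3-en-1-amine | N[C@@H](CC=C)c1c(OCc2ccccc2)cc(OCOC)cc1OCc1ccccc1 | intermediate
12 | methyl N-[(1S)-1-[2,6-bis(benzyloxy)-4-(methoxymethoxy)phenyl]but-3-en-1-yl]carbamate | COC(=O)N[C@@H](CC=C)c1c(OCc2ccccc2)cc(OCOC)cc1OCc1ccccc1 | intermediate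
13 | methyl N-allyl-N-[(1S)-1-[2,6-bis(benzyloxy)-4-(methoxymethoxy)phenyl]but-3-en-1-yl]carbamate | COC(=O)N(CC=C)[C@@H](CC=C)c1c(OCc2ccccc2)cc(OCOC)cc1OCc1ccccc1 | intermediate
14 | methyl (2S)-2-[2,6-bis(benzyloxy)-4-(methoxymethoxy)phenyl]-3,6-dihydro-2H-pyridine-1-carboxylate | COC(=O)N1CC=CC[C@H]1c1c(OCc2ccccc2)cc(OCOC)cc1OCc1ccccc1 | intermediate
15 | methyl (2S)-2-[2,6-bis(benzyloxy)-4-(methoxymethoxy)phenyl]piperidine-1-carboxylate | COC(=O)N1CCCC[C@H]1c1c(OCc2ccccc2)cc(OCOC)cc1OCc1ccccc1 | intermediate
16 | (2S)-2-[2,6-bis(benzyloxy)-4-(methoxymethoxy)phenyl]-1-methylpiperidine | CN1CCCC[C@H]1c1c(OCc2ccccc2)cc(OCOC)cc1OCc1ccccc1 | intermediate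
17 | N-methoxy-N-methylacetamide | CC(=O)N(C)OC | starting material
18 | 1-[2,4-bis(benzyloxy)-6-(methoxymethoxy)-3-[(2S)-1-methylpiperidin-2-yl]phenyl]ethan-1-one | CN1CCCC[C@H]1c1c(OCc2ccccc2)cc(OCOC)c(C(C)=O)c1OCc1ccccc1 | intermediate
19 | N,N-dimethylformamide dimethyl acetal | COC(OC)N(C)C | starting material
20 | (E)-1-[2,4-bis(benzyloxy)-6-(methoxymethoxy)-3-[(2S)-1-methylpiperidin-2-yl]phenyl]-3-(dimethylamino)prop-2-en-1-one | CN1CCCC[C@H]1c1c(OCc2ccccc2)cc(OCOC)c(C(=O)/C=C/N(C)C)c1OCc1ccccc1 | intermediate
21 | 5,7-bis(benzyloxy)-6-[(2S)-1-methylpiperidin-2-yl]-4H-chromen-4-one | CN1CCCC[C@H]1c1c(OCc2ccccc2)cc2occc(=O)c2c1OCc1ccccc1 | intermediate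
22 | 4-(benzyloxy)phenylboronic acid | OB(O)c1ccc(OCc2ccccc2)cc1 | starting material
23 | (2S)-5,7-bis(benzyloxy)-2-[4-(benzyloxy)phenyl]-6-[(2S)-1-methylpiperidin-2-yl]-2,3-dihydro-4H-chromen-4-one | CN1CCCC[C@H]1c1c(OCc2ccccc2)cc2c(c1OCc1ccccc1)C(=O)C[C@@H](c1ccc(OCc3ccccc3)cc1)O2 | intermediate
24 | (2S)-5,7-dihydroxy-2-(4-hydroxyphenyl)-6-[(2S)-1-methylpiperidin-2-yl]-2,3-dihydro-4H-chromen-4-one | CN1CCCC[C@H]1c1c(O)cc2c(c1O)C(=O)C[C@@H](c1ccc(O)cc1)O2 | target

Total step count: 11. Longest linear sequence: 11 steps, from 2,4,6-trihydroxybenzaldehyde 1 to target 24.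

Steps most likely to fail

Step 10. The basic nitrogen may inhibit the palladium catalyst, insertion into the electron-rich 5,7-dialkoxychromone may be slow, and facial selectivity may be insufficient. The fallback builds the flavanone by aldol addition and ring closure with inversion. It sets out from ketone 18: enolisation with B-chlorodiisopinocampheylborane (the antipode that gives the 3R aldol) and NEt3, followed by addition to 4-(benzyloxy)benzaldehyde, should give (3R)-3-[4-(benzyloxy)phenyl]-1-[2,4-bis(benzyloxy)-6-(methoxymethoxy)-3-[(2S)-1-methylpiperidin-2-yl]phenyl]-3-hydroxypropan-1-one F1. Chemoselective cleavage of the phenolic MOM ether (NaHSO4 on silica, CH2Cl2, rt) should give (3R)-3-[4-(benzyloxy)phenyl]-1-[2,4-bis(benzyloxy)-6-hydroxy-3-[(2S)-1-methylpiperidin-2-yl]phenyl]-3-hydroxypropan-1-one F2. Mitsunobu cyclisation (PPh3, diisopropyl azodicarboxylate, THF, 0 °C) with inversion at the carbinol carbon should then give flavanone 23, where the route is rejoined.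

Step 6. The hindered diene may oligomerise, ruthenium hydrides may isomerise the allyl groups before closure, or the in-pot hydrogenation may stall. The fallback closes the piperidine at N1–C6 by alkylation. It sets out from aldehyde 5 and sulfinamide 6, which are condensed (Ti(OEt)4, THF, 60 °C) to sulfinimine 8, this time isolated. Addition of ClCH2CH2CH2CH2MgBr in CH2Cl2 at −48 °C (chelated chair, Si face) should give (R)-N-[(1S)-1-[2,6-bis(benzyloxy)-4-(methoxymethoxy)phenyl]-5-chloropentyl]-2-methylpropane-2-sulfinamide F3. LiN(SiMe3)2 in THF should close the ring by intramolecular N-alkylation to (2S)-2-[2,6-bis(benzyloxy)-4-(methoxymethoxy)phenyl]-1-[(R)-tert-butylsulfinyl]piperidine F4. HCl in MeOH at 0 °C should give (2S)-2-[2,6-bis(benzyloxy)-4-(methoxymethoxy)phenyl]piperidine F5, and reductive methylation (aqueous formaldehyde, NaBH(OAc)3) returns to the route at N-methylpiperidine 16.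

Step 8. n-BuLi may deprotonate the benzylic OCH2 groups (followed by Wittig rearrangement), or ring metalation may be incomplete. The fallback makes the aryl–metal species by electrophilic bromination and halogen–metal exchange. It sets out from 16: N-bromosuccinimide (1 equiv, MeCN, 0 °C, amine masked as its trifluoroacetate salt) should brominate one of the two equivalent free ring positions to give (2S)-2-[2,6-bis(benzyloxy)-3-bromo-4-(methoxymethoxy)phenyl]-1-methylpiperidine F6. Exchange with i-PrMgCl·LiCl (THF, −20 °C) and acylation with N-methoxy-N-methylacetamide 17 returns to the route at ketone 18.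

Further compounds
F1 | step 10 | (3R)-3-[4-(benzyloxy)phenyl]-1-[2,4-bis(benzyloxy)-6-(methoxymethoxy)-3-[(2S)-1-methylpiperidin-2-yl]phenyl]-3-hydroxypropan-1-one | CN1CCCC[C@H]1c1c(OCc2ccccc2)cc(OCOC)c(C(=O)C[C@@H](O)c2ccc(OCc3ccccc3)cc2)c1OCc1ccccc1
F2 | step 10 | (3R)-3-[4-(benzyloxy)phenyl]-1-[2,4-bis(benzyloxy)-6-hydroxy-3-[(2S)-1-methylpiperidin-2-yl]phenyl]-3-hydroxypropan-1-one | CN1CCCC[C@H]1c1c(OCc2ccccc2)cc(O)c(C(=O)C[C@@H](O)c2ccc(OCc3ccccc3)cc2)c1OCc1ccccc1
F3 | step 6 | (R)-N-[(1S)-1-[2,6-bis(benzyloxy)-4-(methoxymethoxy)phenyl]-5-chloropentyl]-2-methylpropane-2-sulfinamide | CC(C)(C)[S@@](=O)N[C@@H](CCCCCl)c1c(OCc2ccccc2)cc(OCOC)cc1OCc1ccccc1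
F4 | step 6 | (2S)-2-[2,6-bis(benzyloxy)-4-(methoxymethoxy)phenyl]-1-[(R)-tert-butylsulfinyl]piperidine | CC(C)(C)[S@@](=O)N1CCCC[C@H]1c1c(OCc2ccccc2)cc(OCOC)cc1OCc1ccccc1
F5 | step 6 | (2S)-2-[2,6-bis(benzyloxy)-4-(methoxymethoxy)phenyl]piperidine | N1CCCC[C@H]1c1c(OCc2ccccc2)cc(OCOC)cc1OCc1ccccc1
F6 | step 8 | (2S)-2-[2,6-bis(benzyloxy)-3-bromo-4-(methoxymethoxy)phenyl]-1-methylpiperidine | CN1CCCC[C@H]1c1c(OCc2ccccc2)cc(OCOC)c(Br)c1OCc1ccccc1
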